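**Remark on the chemistry (assumption):** (E)-pent-3-en-1-ol is taken as a purchasable material of high geometric purity; its alkene geometry is carried unchanged into the cyclisation precursor.

## Structural features

The target is a single cyclohexane ring carrying four halogens and no other heteroatom. It is numbered here C1 (quaternary, methyl and chlorine), C2 (CH2), C3 (quaternary, methyl and bromine), C4 (CH carrying the (E)-2-chloroethenyl chain C9=C10), C5 (CH2) and C6 (CHBr). The four stereocentres form two adjacent pairs: C6/C1 (secondary bromide next to tertiary chloride, halogens cis on the ring) and C3/C4 (tertiary bromide trans to the side chain). The pairs are tied together by the 1,3-cis relationship of the C6 bromine and the C4 side chain. In this numbering the configurations are 1R, 3R, 4S and 6S. Both tertiary halides ionise and eliminate easily, the vicinal bromide/chloride pair can be lost to low-valent metals, and the chloroalkene must stay E, so late intermediates tolerate neither strong base, strong Lewis acid nor reducing metals. The real difficulty is that no oxygen function is available to steer reagents, that the cis C1–Cl/C6–Br pair cannot come from an anti addition to a ring alkene, and that neither tertiary halide can be made by displacement. The key step uses the fact that the C3 methyl/bromine pair beside the C4 alkenyl group is the Markovnikov HBr adduct of a C3 methylidene. C3 and C4 with their appendages then form a 1,4-diene, the product pattern of an enyne Alder-ene reaction that closes the ring at C3–C4. The cis C1/C6 dihalide in turn corresponds to an anti addition across an acyclic (E)-alkene, so it can be fixed before the ring exists.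

## Logic of the disconnections

**17 to 16.** The C3–Br bond and one C–H bond of the C3 methyl group are removed, giving 16. The tertiary bromide is the most labile group and is best made last, and a methylidene is its natural Markovnikov precursor. One stereocentre disappears. The forward addition must be Markovnikov, must leave the chloroalkene and the C1–Cl bond alone, and must deliver bromine to the face of C3 away from the C4 chain.

**16 to 14 and 15.** The C9=C10 bond is cut by a metathesis transform. The terminal vinyl group of 14 is exactly what the ring-forming step leaves behind, so no functional-group adjustment is needed. The forward step must be E-selective and must react at the monosubstituted alkene and not at the methylidene.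

**14 to 13 (key).** The C3–C4 bond is cut. The 1,4-diene of 14 is an Alder-ene retron: C3 and its methylidene come from a terminal alkyne, C4 and the vinyl group from an (E)-butenyl unit. The ring and the C4 stereocentre disappear, leaving an acyclic chain whose only stereocentres are the C1/C6 dihalide. The forward step must close a six-membered ring, set C4 cis to the C6 bromine, eliminate towards the methyl group and leave both carbon–halogen bonds intact.

**13 to 11 (through 12).** The C1–Cl bond is traced back to a C1–O bond of the same configuration. A tertiary chloride cannot be made by direct displacement, but the neighbouring bromine allows two successive inversions. The forward step demands ionisation with bromine participation, chloride attack at the tertiary end of the bridged ion, and no elimination.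

**11 to 10.** The C6–Br bond is cut and its carbon joined to the C1 oxygen, giving an epoxide. Trans opening supplies the anti bromine/oxygen relationship, and both heteroatom-bearing centres are merged into one functional group. The forward step needs bromide attack at the secondary carbon with inversion.

**10 to 6 and 7 (through 8 and 9).** The sp3–sp bond C2–C3 and the C–Si bond are cut. This places a hydroxymethyl group on the future C1, so that the epoxide sits in an epoxy alcohol. The forward step is a displacement at a CH2 next to a fully substituted epoxide carbon, which must outrun epoxide opening.

**6 to 5.** Both C–O bonds of the epoxide are removed. The allylic hydroxyl makes the epoxidation directed, enantioselective and chemoselective over the remote alkene. No stereocentre remains in 5. The forward step must select the correct alkene face.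

**5 to 4, then 1 and 2 (through 3).** The C–O oxidation level is adjusted and the trisubstituted alkene (the future C1–C6 bond) is cut by a Wittig transform. A stabilised ylide secures the E geometry that later becomes the cis C1/C6 relationship, and the remote (E)-alkene is bought in 1. The forward step must avoid isomerisation of the β,γ-unsaturated aldehyde 3.

## Other disconnections considered

**Alternative 1:** The cut is C4–C5, with a lactone C1–O bond broken in the same event.
- **Forward key step:** the six-membered vinyl lactone (6R)-6-ethenyl-6-methyl-4-methylideneoxan-2-one A1 would be converted into its silyl ketene acetal (lithium diisopropylamide, Me3SiCl). An Ireland–Claisen [3,3] shift through the boat imposed by the ring contracts it to the carbocycle. Hydrolysis of the silyl ester gives (1R)-4-methyl-2-methylidenecyclohex-3-ene-1-carboxylic acid A2.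
- **In favour:** the rearrangement is concerted and suprafacial, so the configuration of a chiral-pool tertiary allylic carbinol is transferred to C4 with high fidelity. The C3 methylidene and a C1=C6 alkene appear at once, and no transition metal is needed.
- **Against:** A2 holds C1/C6 as a ring alkene. Anti bromochlorination of a ring alkene gives the trans dihalide, whereas the target needs cis. The route would have to pass through an epoxide opened twice with inversion (chloride at the tertiary carbon, then invertive bromination of a hindered secondary alcohol) and find facial selectivity from the remote C4 centre. The acid must also be taken through a β,γ-unsaturated aldehyde, epimerisable at C4, before the chloroalkene can be made.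
- **Comparison:** on control of C4 the alternative is the better plan (pericyclic chirality transfer against a chair preference in a carbopalladation). On mechanism both ring closures are well understood and comparable. On structure the chosen plan is ahead, because both ring halogens arrive with defined configuration. On step economy A2 would need clearly more steps after ring closure than the two of the chosen plan, besides the assembly of A1.

**Alternative 2:** The cuts are C4–C5 and C1–C6, a Diels–Alder disconnection.
- **Forward key step:** a cationic chiral oxazaborolidine Lewis acid would activate an α-bromo enal towards a 1-silyloxy diene. The [4+2] cycloaddition would give [(1R,4R,5S)-5-bromo-5-formyl-2,4-dimethyl-4-(triethylsilyloxy)cyclohex-2-en-1-yl]methyl 2,2-dimethylpropanoate A3.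
- **In favour:** two C–C bonds, the ring and up to three stereocentres (C1, C4, C6) are formed in one catalytic enantioselective step from simple fragments, and the C6 bromine arrives with the dienophile. On convergence and on the number of bonds and stereocentres made in the key step, the alternative is the better plan.
- **Against:** the diene terminus that becomes C1 is fully substituted, which slows the cycloaddition and makes the endo/exo and facial outcome of an asynchronous transition state hard to predict. A3 then carries several groups in the wrong state. The formyl group on C6 must be excised with the C–Br bond intact. The silyloxy group on a tertiary allylic carbon must be exchanged for chlorine with defined configuration. The C2=C3 alkene must add HBr regio- and stereoselectively. The pivalate must be carried on to the chloroalkene.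
- **Comparison:** the mechanism of the key step is as well founded as the enyne cyclisation. On structure the chosen plan leaves the ring with its C1 and C6 halogens already final. On step economy the long functional-group editing after A3 outweighs the convergent start.

**Alternative 3:** The cut is C1–C2, a carbonyl-ene disconnection.
- **Forward key step:** Me2AlCl would coordinate the ketone of (3S,5S)-3-bromo-5-[(E)-2-chloroethenyl]-6-methylhept-6-en-2-one A4. The terminal carbon of the isopropenyl group attacks the carbonyl carbon while a methyl hydrogen moves to oxygen. The product is (1R,2S,4S)-2-bromo-4-[(E)-2-chloroethenyl]-1-methyl-5-methylidenecyclohexan-1-ol A5.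
- **In favour:** the chloroalkene and the C6 bromine are in place before ring closure, so no metathesis is needed; on this point the alternative is the better plan. The α-bromo ketone centre can epimerise, so both epimers of A4 may funnel into one product. The C3 methylidene is produced as in the chosen plan, and the number of steps after ring closure is the same (two), so there the plans are equal.
- **Against:** in A5 the tertiary hydroxyl on C1 is cis to the C6 bromine within the ring. The bromine cannot reach the backside of the C1–O bond, so replacing OH by Cl with retention cannot rely on bromine participation. It would rest on ion-pair return from a tertiary cation, with elimination and attack from the other face as competitors. The configuration at C1 in the ene step depends on a balance of dipole and chelation effects with the α-bromine. A4 itself needs an enantioselective construction of C4 with the chloroalkene attached.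
- **Comparison:** both plans close the ring by an ene-type process, with comparable mechanistic confidence in the closure itself. Structurally the chosen plan fixes C1 and C6 by stereospecific acyclic reactions, whereas the alternative postpones the C1–Cl bond to a step without a stereochemical handle.

Key step: step 7

## Route

**Step 1**
Reactants: 1 (E)-pent-3-en-1-ol; 2 ethyl 2-(triphenyl-λ5-phosphanylidene)propanoate
Product: 4 ethyl (2E,5E)-2-methylhepta-2,5-dienoate, via (E)-pent-3-enal 3 (not isolated)
Conditions: Dess–Martin periodinane, NaHCO3, CH2Cl2, 0 °C to rt; then 2, rt
Reagents that add atoms: none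
Why: Dess–Martin oxidation gives the β,γ-unsaturated aldehyde under buffered, non-basic conditions, and the Wittig reaction of the stabilised α-methyl ylide in the same flask, so that the aldehyde is never concentrated, should give the (E)-trisubstituted enoate because oxaphosphetane formation is reversible for stabilised ylides; the existing (E)-alkene is not touched.

**Step 2**
Reactants: 4 ethyl (2E,5E)-2-methylhepta-2,5-dienoate
Product: 5 (2E,5E)-2-methylhepta-2,5-dien-1-ol
Conditions: i-Bu2AlH, CH2Cl2, −78 to 0 °C; aq. potassium sodium tartrate
Reagents that add atoms: none
Why: Hydride reduction of the conjugated ester by i-Bu2AlH proceeds by 1,2-delivery to the allylic alcohol without touching either alkene; no stereocentre is formed.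

**Step 3**
Reactants: 5 (2E,5E)-2-methylhepta-2,5-dien-1-ol
Product: 6 [(2R,3R)-3-[(2E)-but-2-en-1-yl]-2-methyloxiran-2-yl]methanol
Conditions: Ti(OiPr)4 (10 mol %), D-(−)-diisopropyl tartrate (12 mol %), t-BuOOH, 4 Å molecular sieves, CH2Cl2, −20 °C
Reagents that add atoms: tert-butyl hydroperoxide, CC(C)(C)OO
Why: Sharpless asymmetric epoxidation: the titanium tartrate complex binds the allylic hydroxyl, so only the 2,3-alkene reacts and the remote (E)-alkene is left; D-(−)-tartrate gives the (2R,3R)-epoxide (the mirror image of the (2S,3S) outcome of L-(+)-tartrate with (E)-allylic alcohols), which fixes the configuration of the future C1 oxygen and, after inversion in step 5, of the C6 bromide.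

**Step 4**
Reactants: 6 [(2R,3R)-3-[(2E)-but-2-en-1-yl]-2-methyloxiran-2-yl]methanol; 7 ethynyl(trimethyl)silane
Product: 10 (2R,3R)-3-[(2E)-but-2-en-1-yl]-2-methyl-2-(prop-2-yn-1-yl)oxirane, via the epoxy triflate 8 (not isolated), via the silylated alkyne 9 (not isolated)
Conditions: Tf2O, 2,6-lutidine, CH2Cl2, −78 °C; then LiC≡CSiMe3 (from 7, n-BuLi), THF, DMPU, −78 to −20 °C; then K2CO3, MeOH, rt
Reagents that add atoms: trifluoromethanesulfonic anhydride, O=S(=O)(OS(=O)(=O)C(F)(F)F)C(F)(F)F (its atoms stay only in 8)
Why: Triflation, SN2 alkylation of a lithium acetylide and base-catalysed protodesilylation: without a Lewis acid the acetylide displaces the primary triflate far faster than it opens the trisubstituted epoxide, the fully substituted neighbouring carbon rules out β-elimination, methanolysis then cleaves the C(sp)–Si bond, and neither stereocentre is involved; this forms the C2–C3 bond.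

**Step 5**
Reactants: 10 (2R,3R)-3-[(2E)-but-2-en-1-yl]-2-methyl-2-(prop-2-yn-1-yl)oxirane
Product: 11 (4R,5S,7E)-5-bromo-4-methylnon-7-en-1-yn-4-ol
Conditions: Li2NiBr4, THF, 0 °C to rt; pH 7 buffer
Reagents that add atoms: dilithium tetrabromonickelate, [Li+].[Li+].[Ni+2].[Br-].[Br-].[Br-].[Br-]
Why: Epoxide ring opening by the soft bromide of Li2NiBr4 under nearly neutral conditions follows an SN2 course at the less substituted carbon, so bromine enters the future C6 with inversion (5S) while the tertiary C–O bond keeps its configuration (4R); a regioisomeric bromohydrin would ionise to the same bromonium ion in step 6.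

**Step 6**
Reactants: 11 (4R,5S,7E)-5-bromo-4-methylnon-7-en-1-yn-4-ol
Product: 13 (4R,5S,7E)-5-bromo-4-chloro-4-methylnon-7-en-1-yne, via the tertiary chlorosulfite 12 (not isolated)
Conditions: SOCl2, CH2Cl2, −20 to 0 °C
Reagents that add atoms: thionyl chloride, ClS(Cl)=O
Why: Deoxychlorination with neighbouring-group participation: the chlorosulfite ionises with backside assistance from the anti-periplanar bromine, and chloride opens the bromonium ion at its tertiary carbon, again with inversion, so two inversions give net retention at the future C1 (4R) while C6 is unchanged; leaving out an amine base suppresses E2 loss of the chlorosulfite.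

**Step 7**
Reactants: 13 (4R,5S,7E)-5-bromo-4-chloro-4-methylnon-7-en-1-yne
Product: 14 (1S,2R,5S)-1-bromo-2-chloro-5-ethenyl-2-methyl-4-methylidenecyclohexane
Conditions: Pd(OAc)2 (5 mol %), PPh3 (10 mol %), AcOH (20 mol %), PhH, 60 °C
Reagents that add atoms: none
Why: Zerovalent palladium formed from Pd(OAc)2 and PPh3 is protonated by AcOH to a hydridopalladium acetate of divalent palladium, which adds syn across the terminal alkyne so that palladium sits on C3 and hydrogen on the future methylidene carbon. The alkenylpalladium then inserts the (E)-alkene intramolecularly, forming C3–C4 and placing palladium on C9, and β-hydride elimination from the C10 methyl group releases the vinyl group and returns the hydride. The closest known reaction type is the palladium-catalysed cycloisomerisation (Alder-ene reaction) of 1,6- and 1,7-enynes to 1,4-dienes. The six-membered ring closes in a 6-exo-trig carbopalladation. The only new stereocentre, C4, is controlled by the existing C6 centre through a chair-like insertion transition state in which the C6 bromine and the reacting alkene are both equatorial (C1 chlorine axial, C1 methyl equatorial), which gives the 4,6-cis product. The step needs β-hydride elimination towards the methyl group and not towards C4–H, which is secured because the new exocyclic methylene stays coordinated to palladium and holds the Pd–C9 bond away from C4–H while the methyl hydrogens rotate freely into a syn arrangement. It also needs both halides to be spectators, which the nearly neutral conditions and the poor reactivity of unactivated secondary bromides and tertiary chlorides towards triphenylphosphine-ligated palladium provide, and ring closure is helped by the fully substituted C1 in the tether.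

**Step 8**
Reactants: 14 (1S,2R,5S)-1-bromo-2-chloro-5-ethenyl-2-methyl-4-methylidenecyclohexane; 15 (E)-1,2-dichloroethene
Product: 16 (1S,2R,5S)-1-bromo-2-chloro-5-[(E)-2-chloroethenyl]-2-methyl-4-methylidenecyclohexane
Conditions: 15 (excess), Mo(NC6F5)(CHCMe2Ph)(2,5-Me2C4H2N)(OAr) (5 mol %, OAr = 2,6-bis(2,4,6-triethylphenyl)phenoxide), PhH, rt
Reagents that add atoms: none
Why: Cross-metathesis: the molybdenum alkylidene engages the monosubstituted vinyl group and (E)-1,2-dichloroethene, and the chloro-substituted metallacyclobutane collapses under kinetic control to the (E)-chloroalkene; the 1,1-disubstituted methylidene reacts far more slowly, and a substrate with alkyl halides and no protic group suits this catalyst class.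

**Step 9**
Reactants: 16 (1S,2R,5S)-1-bromo-2-chloro-5-[(E)-2-chloroethenyl]-2-methyl-4-methylidenecyclohexane
Product: 17 (1R,2S,4S,5R)-1,4-dibromo-5-chloro-2-[(E)-2-chloroethenyl]-1,5-dimethylcyclohexane
Conditions: Co(acac)2 (25 mol %), t-BuOOH (25 mol %), Et3SiH, TsBr, n-PrOH, rt
Reagents that add atoms: 4-methylbenzenesulfonyl bromide, Cc1ccc(cc1)S(Br)(=O)=O
Why: Markovnikov hydrobromination by metal-hydride hydrogen atom transfer (Mukaiyama type): a cobalt hydride transfers hydrogen to the terminal carbon of the methylidene and the tertiary C3 radical abstracts bromine from TsBr; in the chair that keeps the C4 and C6 substituents equatorial the axial C1–Cl blocks axial approach to C3, so bromine should enter equatorially, trans to the C4 chain (R at the new centre), while the chloroalkene and the alkyl halides are inert to these radical conditions.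

## Compound list

1 | (E)-pent-3-en-1-ol | OCC/C=C/C | starting material
2 | ethyl 2-(triphenyl-λ5-phosphanylidene)propanoate | CCOC(=O)C(C)=P(c1ccccc1)(c1ccccc1)c1ccccc1 | starting material
3 | (E)-pent-3-enal | O=CC/C=C/C | intermediate (not isolated)
4 | ethyl (2E,5E)-2-methylhepta-2,5-dienoate | CCOC(=O)/C(C)=C/C/C=C/C | intermediate
5 | (2E,5E)-2-methylhepta-2,5-dien-1-ol | OC/C(C)=C/C/C=C/C | intermediate
6 | [(2R,3R)-3-[(2E)-but-2-en-1-yl]-2-methyloxiran-2-yl]methanol | OC[C@@]1(C)O[C@@H]1C/C=C/C | intermediate
7 | ethynyl(trimethyl)silane | C#C[Si](C)(C)C | starting material
8 | [(2R,3R)-3-[(2E)-but-2-en-1-yl]-2-methyloxiran-2-yl]methyl trifluoromethanesulfonate | FC(F)(F)S(=O)(=O)OC[C@@]1(C)O[C@@H]1C/C=C/C | intermediate (not isolated)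
9 | trimethyl{3-[(2R,3R)-3-[(2E)-but-2-en-1-yl]-2-methyloxiran-2-yl]prop-1-yn-1-yl}silane | C[Si](C)(C)C#CC[C@@]1(C)O[C@@H]1C/C=C/C | intermediate (not isolated)
10 | (2R,3R)-3-[(2E)-but-2-en-1-yl]-2-methyl-2-(prop-2-yn-1-yl)oxirane | C#CC[C@@]1(C)O[C@@H]1C/C=C/C | intermediate
11 | (4R,5S,7E)-5-bromo-4-methylnon-7-en-1-yn-4-ol | C#CC[C@@](C)(O)[C@@H](Br)C/C=C/C | intermediate
12 | (4R,5S,7E)-5-bromo-4-methylnon-7-en-1-yn-4-yl chlorosulfite | C#CC[C@@](C)(OS(Cl)=O)[C@@H](Br)C/C=C/C | intermediate (not isolated)
13 | (4R,5S,7E)-5-bromo-4-chloro-4-methylnon-7-en-1-yne | C#CC[C@@](C)(Cl)[C@@H](Br)C/C=C/C | intermediate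
14 | (1S,2R,5S)-1-bromo-2-chloro-5-ethenyl-2-methyl-4-methylidenecyclohexane | C[C@@]1(Cl)CC(=C)[C@H](C=C)C[C@@H]1Br | intermediate
15 | (E)-1,2-dichloroethene | Cl/C=C/Cl | starting material
16 | (1S,2R,5S)-1-bromo-2-chloro-5-[(E)-2-chloroethenyl]-2-methyl-4-methylidenecyclohexane | C[C@@]1(Cl)CC(=C)[C@H](/C=C/Cl)C[C@@H]1Br | intermediate
17 | (1R,2S,4S,5R)-1,4-dibromo-5-chloro-2-[(E)-2-chloroethenyl]-1,5-dimethylcyclohexane | C[C@@]1(Cl)C[C@@](C)(Br)[C@H](/C=C/Cl)C[C@@H]1Br | target

## Step count and least certain steps

Total step count: 9. Longest linear sequence: 9 steps (1 to 17).

**Step 7 (key step).** Closure of a six-membered ring from a 1,7-enyne is slower than five-membered closure, so alkyne oligomerisation may compete. The chair preference that sets C4 is modest, so facial selectivity of the carbopalladation may erode. β-Hydride elimination may turn towards C4–H and give a conjugated diene. Zerovalent palladium may also strip the vicinal bromide/chloride pair reductively. Fallback, from 13: bromoboration of the terminal alkyne with B-bromo-9-borabicyclo[3.3.1]nonane and protonolysis of the alkenylborane with AcOH would give (4R,5S,7E)-2,5-dibromo-4-chloro-4-methylnona-1,7-diene F1. An intramolecular Heck reaction (Pd(OAc)2, PPh3, Ag2CO3, MeCN, 70 °C) then reaches the same alkenylpalladium species by oxidative addition, closes C3–C4 in the 6-exo mode and eliminates towards the methyl group. The fallback returns to the route at 14.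

**Step 6.** The tertiary chlorosulfite may lose the elements of HOS(O)Cl by elimination instead of ionising with bromine participation. Chloride may also open the bromonium ion at the secondary carbon, which amounts to a 1,2-bromine shift. Both follow from the ease with which a tertiary centre ionises. Fallback, from 10: the leaving group is moved to the secondary oxygen. Opening of the epoxide at the tertiary carbon with MgBr2·OEt2 (Et2O, −20 °C, inversion) would give (4S,5R,7E)-4-bromo-4-methylnon-7-en-1-yn-5-ol F2, and mesylation (MsCl, Et3N) would give (4S,5R,7E)-4-bromo-4-methylnon-7-en-1-yn-5-yl methanesulfonate F3. Ionisation of F3 in (CF3)2CHOH–CH2Cl2 with Et4NCl, assisted by the tertiary bromine, leads to the same bromonium ion, which chloride opens at the tertiary carbon. The fallback returns at 13.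

**Step 9.** Facial selectivity of bromine-atom transfer to the planar C3 radical may be poor, because torsional preference for axial attack opposes the steric shielding by the axial C1–Cl. Hydrogen atom transfer to the chloroalkene is a minor second risk. Fallback, from 16: polar Markovnikov addition of anhydrous HBr (from Me3SiBr and MeOH, CH2Cl2, −78 °C). The stereo-determining event then becomes collapse of a tertiary cation/bromide ion pair instead of atom transfer to a radical. The fallback returns at 17 and makes no new compound (entry F0).

**Step 8.** The chloromethylidene intermediate may decompose before turnover, and initiation at the α-branched vinyl group next to the methylidene may be slow. Either would lead to low conversion or loss of E selectivity. Fallback, from 14: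
- cross-metathesis with vinylboronic acid pinacol ester (second-generation Grubbs catalyst, CH2Cl2, 40 °C) would give 2-{(E)-2-[(1S,4R,5S)-5-bromo-4-chloro-4-methyl-2-methylidenecyclohexyl]ethenyl}-4,4,5,5-tetramethyl-1,3,2-dioxaborolane F4;
- KHF2 in aqueous MeOH would give potassium trifluoro{(E)-2-[(1S,4R,5S)-5-bromo-4-chloro-4-methyl-2-methylidenecyclohexyl]ethenyl}borate F5;
- chlorodeboronation with trichloroisocyanuric acid (EtOAc–H2O, rt) proceeds with retention of alkene geometry and returns at 16.

**Step 4.** Displacement at the CH2 next to the fully substituted epoxide carbon may be slow enough for the triflate to decompose or for the acetylide to open the epoxide. Fallback, from 5, with the alkyne introduced at the allylic stage and the epoxide made without a directing group: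
- CBr4 and PPh3 would give (2E,5E)-1-bromo-2-methylhepta-2,5-diene F6;
- copper-catalysed coupling with ethynylmagnesium bromide (CuCl, THF) would give (4E,7E)-4-methylnona-4,7-dien-1-yne F7;
- Shi epoxidation with the D-fructose-derived ketone (KHSO5 as its triple salt with KHSO4 and K2SO4, K2CO3, MeCN–dimethoxymethane–aqueous buffer, 0 °C) should deliver the (R,R)-epoxide at the more electron-rich trisubstituted alkene, if conversion is held short of completion. The fallback returns at 10.

## Further compounds

F1 | step 7 | (4R,5S,7E)-2,5-dibromo-4-chloro-4-methylnona-1,7-diene | C=C(Br)C[C@@](C)(Cl)[C@@H](Br)C/C=C/C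
F2 | step 6 | (4S,5R,7E)-4-bromo-4-methylnon-7-en-1-yn-5-ol | C#CC[C@](C)(Br)[C@H](O)C/C=C/C
F3 | step 6 | (4S,5R,7E)-4-bromo-4-methylnon-7-en-1-yn-5-yl methanesulfonate | C#CC[C@](C)(Br)[C@H](OS(C)(=O)=O)C/C=C/C
F0 | step 9 | none | none
F4 | step 8 | 2-{(E)-2-[(1S,4R,5S)-5-bromo-4-chloro-4-methyl-2-methylidenecyclohexyl]ethenyl}-4,4,5,5-tetramethyl-1,3,2-dioxaborolane | C[C@@]1(Cl)CC(=C)[C@H](/C=C/B2OC(C)(C)C(C)(C)O2)C[C@@H]1Br
F5 | step 8 | potassium trifluoro{(E)-2-[(1S,4R,5S)-5-bromo-4-chloro-4-methyl-2-methylidenecyclohexyl]ethenyl}borate | C[C@@]1(Cl)CC(=C)[C@H](/C=C/[B-](F)(F)F)C[C@@H]1Br.[K+]
F6 | step 4 | (2E,5E)-1-bromo-2-methylhepta-2,5-diene | BrC/C(C)=C/C/C=C/C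
F7 | step 4 | (4E,7E)-4-methylnona-4,7-dien-1-yne | C#CC/C(C)=C/C/C=C/C
A1 | alternative 1 | (6R)-6-ethenyl-6-methyl-4-methylideneoxan-2-one | C=C[C@@]1(C)CC(=C)CC(=O)O1
A2 | alternative 1 | (1R)-4-methyl-2-methylidenecyclohex-3-ene-1-carboxylic acid | OC(=O)[C@@H]1CC=C(C)CC1=C
A3 | alternative 2 | [(1R,4R,5S)-5-bromo-5-formyl-2,4-dimethyl-4-(triethylsilyloxy)cyclohex-2-en-1-yl]methyl 2,2-dimethylpropanoate | C[C@@]1(O[Si](CC)(CC)CC)C=C(C)[C@H](COC(=O)C(C)(C)C)C[C@@]1(Br)C=O
A4 | alternative 3 | (3S,5S)-3-bromo-5-[(E)-2-chloroethenyl]-6-methylhept-6-en-2-one | CC(=O)[C@@H](Br)C[C@@H](/C=C/Cl)C(C)=C
A5 | alternative 3 | (1R,2S,4S)-2-bromo-4-[(E)-2-chloroethenyl]-1-methyl-5-methylidenecyclohexan-1-ol | C[C@@]1(O)CC(=C)[C@H](/C=C/Cl)C[C@@H]1Br
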